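**Retrosynthetic overview**

1. The target is the 3,4-cis (3R,4R) isoflavan-4-ol. Both stereocentres come from a racemic isoflavanone by asymmetric transfer hydrogenation with dynamic kinetic resolution, because C3 is benzylic and α to the C4 carbonyl and therefore epimerises; the 5-OH comes from 5-OMe by boron chelation to the peri C4 carbonyl.
2. The isoflavanone is cut at C2–C3 and C4–C4a of the pyranone ring (ring C) in one operation: a cationic formal [4+2] annulation of an O-aryl oxocarbenium ion (O1=C2H2+ on a 3,5-dimethoxyphenyl ring A) with the aryl ynol ether ArB–C3≡C4–OEt.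
3. Enabling feature: C2 is a methylene on O1 (latent oxocarbenium carbon); C4a lies ortho to O1 and ortho/para to the meta-placed oxygens on C5 and C7 of a phloroglucinol-type ring A, so it is the most nucleophilic ring carbon and both ortho sites are equivalent in the dimethyl ether; C4 carries oxygen and C3 the aryl group, which is the polarity pattern of an ynol ether.
4. The ynol ether comes from 4-bromo-3-methoxyphenol (iodination, silylation, I/Mg exchange–prenylation, Negishi alkynylation); the oxocarbenium precursor comes from 3,5-dimethoxyphenol and chloromethyl pivalate.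
5. Ring order: rings A and B are purchased; ring C is the only ring formed (step 6); redox and protecting-group adjustment follow.

Key step: step 6

Assumption: the SMILES is read as the 3,4-cis (3R,4R) isomer; acid-labile compounds 8, 14 and 15 are purified on base-washed silica. ArB below means 2-methoxy-5-(3-methylbut-2-en-1-yl)-4-(triisopropylsilyloxy)phenyl.

**Route**

Step 1
Reactants: 1 3,5-dimethoxyphenol
Product: 2 (3,5-dimethoxyphenoxy)methyl pivalate
Conditions: chloromethyl pivalate (1.2 equiv), K2CO3, NaI (cat.), DMF, rt
Reagents that add atoms: chloromethyl pivalate, CC(C)(C)C(=O)OCCl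
Why: Williamson O-alkylation of the phenoxide by the activated α-acyloxyalkyl halide (iodide-catalysed) is the standard entry to pivaloyloxymethyl aryl ethers and installs the future C2 as an O,O-acetal carbon that a silyl triflate can ionise; no stereocenter is formed.

Step 2
Reactants: 3 4-bromo-3-methoxyphenol
Product: 4 4-bromo-2-iodo-5-methoxyphenol
Conditions: N-iodosuccinimide (1.05 equiv), TsOH·H2O (cat.), MeCN, 0 °C → rt
Reagents that add atoms: N-iodosuccinimide, O=C1CCC(=O)N1I
Why: Electrophilic aromatic iodination should go to the only unhindered activated position, ortho to OH and para to OMe, since the site para to OH carries Br and the site between OH and OMe is flanked on both sides; no stereocenter is formed.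

Step 3
Reactants: 4 4-bromo-2-iodo-5-methoxyphenol
Product: 5 (4-bromo-2-iodo-5-methoxyphenoxy)triisopropylsilane
Conditions: TIPSCl, imidazole, DMF, rt
Reagents that add atoms: chlorotriisopropylsilane, CC(C)[Si](Cl)(C(C)C)C(C)C
Why: Standard phenol silylation; the triisopropylsilyl ether should tolerate the Grignard, zinc, Lewis-acid and BCl3 steps and prevents cyclisation of the later ortho-prenyl phenol.

Step 4
Reactants: 5 (4-bromo-2-iodo-5-methoxyphenoxy)triisopropylsilane
Product: 7 [4-bromo-5-methoxy-2-(3-methylbut-2-en-1-yl)phenoxy]triisopropylsilane, via arylmagnesium chloride 6 (not isolated)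
Conditions: i-PrMgCl·LiCl (1.1 equiv), THF, −30 °C; then CuBr·SMe2 (5 mol %), prenyl bromide (1.5 equiv), −30 → 0 °C
Reagents that add atoms: 1-bromo-3-methylbut-2-ene (prenyl bromide), CC(C)=CCBr
Why: Iodine–magnesium exchange is selective for the aryl iodide over the bromide at low temperature, and copper-catalysed allylic substitution in the Grignard-rich (diarylcuprate) regime should couple at the primary carbon of prenyl bromide, because attack at the other terminus would have to create an aryl-bearing quaternary carbon.

Step 5
Reactants: 7 [4-bromo-5-methoxy-2-(3-methylbut-2-en-1-yl)phenoxy]triisopropylsilane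
Product: 8 [4-(ethoxyethynyl)-5-methoxy-2-(3-methylbut-2-en-1-yl)phenoxy]triisopropylsilane
Conditions: ethoxyethyne (1.5 equiv), n-BuLi, THF, −78 °C; ZnCl2, −78 °C → rt; then 7, Pd2(dba)3 (2 mol %), XPhos (8 mol %), THF, 40 °C
Reagents that add atoms: ethoxyethyne, C#COCC
Why: Negishi alkynylation: the (ethoxyethynyl)zinc chloride made in the flask transmetalates readily, the bulky biarylphosphine lets zerovalent palladium insert into the electron-rich aryl bromide at a temperature at which the ynol ether does not fragment, and the non-acidic medium avoids its hydration.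

Step 6
Reactants: 2 (3,5-dimethoxyphenoxy)methyl pivalate; 8 [4-(ethoxyethynyl)-5-methoxy-2-(3-methylbut-2-en-1-yl)phenoxy]triisopropylsilane
Product: 11 rac-5,7-dimethoxy-3-ArB-chroman-4-one, via aryloxymethyl oxocarbenium triflate 9 (not isolated), via 4-ethoxy-2H-chromene 10 (not isolated)
Conditions: 8 (1.0 equiv), 2,6-di-tert-butyl-4-methylpyridine (1.5 equiv), TMSOTf (1.3 equiv), CH2Cl2, −78 °C, slow addition of 2 (1.3 equiv), then → −30 °C; then 1 M aq. HCl, THF, 0 °C → rt
Reagents that add atoms: water, O
Why: Proposed new method: TMSOTf should ionise the pivaloyloxymethyl ether 2 to the O-aryl oxocarbenium ion 9, whose CH2 carbon is attacked by the aryl-bearing carbon of ynol ether 8 (C2–C3 bond) because only this orientation gives an oxygen-stabilised ketenium (1-ethoxyvinyl) cation; that cationic carbon is then captured by the ortho carbon of the 3,5-dimethoxyphenoxy ring (C4–C4a bond), proton loss gives enol ether 10, and dilute acid hydrolyses it to ketone 11. The closest known reaction types are the oxa-Povarov reaction (formal [4+2] of aryl oxocarbenium ions with alkenes), the Povarov-type and thionium [4+2] annulations with alkynes that give quinolines and 2H-thiochromenes, and the ketenium/keteniminium Friedel–Crafts cyclisations of ynol ethers and ynamides; the pairing of an O-aryl oxocarbenium ion with an ynol ether is new. Ring C closes by a six-membered intramolecular Friedel–Crafts attack that is exo with respect to the C=O+ bond of the ketenium ion and leaves the C3=C4 enol ether bond inside the ring. The only stereocenter that appears, C3, arises on hydrolysis and is deliberately left racemic, since it is epimerisable and is set together with C4 in step 9. The step needs alkyne regioselectivity (secured by the ethoxy group), site selectivity on ring A (secured by the two equivalent ortho positions of the symmetric 3,5-dimethoxyphenoxy unit, each activated by two ortho oxygens and one para oxygen) and chemoselectivity over the prenyl alkene, ring B and a second molecule of 2 (secured by the much higher nucleophilicity of the ynol ether, slow addition of 2 and the hindered base that removes TfOH).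

Step 7
Reactants: 11 rac-5,7-dimethoxy-3-ArB-chroman-4-one
Product: 12 rac-5-hydroxy-7-methoxy-3-ArB-chroman-4-one
Conditions: BCl3 (1.5 equiv), CH2Cl2, −78 → −40 °C; then aq. NaHCO3
Reagents that add atoms: none
Why: Chelation-controlled ether cleavage: boron bridges the C4 carbonyl oxygen and the peri 5-OMe oxygen in a six-membered chelate so that chloride removes only that methyl group, while 7-OMe, 2'-OMe, the aryl silyl ether and, at low temperature, the prenyl alkene cannot enter such a chelate and should stay intact.

Step 8
Reactants: 12 rac-5-hydroxy-7-methoxy-3-ArB-chroman-4-one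
Product: 13 rac-5-(tert-butyldimethylsilyloxy)-7-methoxy-3-ArB-chroman-4-one
Conditions: TBSCl, imidazole, DMAP (cat.), DMF, 40 °C
Reagents that add atoms: tert-butylchlorodimethylsilane, CC(C)(C)[Si](C)(C)Cl
Why: Phenol silylation breaks the OH···O=C hydrogen bond and prevents phenoxide formation under the amine-rich reduction conditions, both of which would deactivate the ketone; C3 stays racemic.

Step 9
Reactants: 13 rac-5-(tert-butyldimethylsilyloxy)-7-methoxy-3-ArB-chroman-4-one
Product: 14 (3R,4R)-5-(tert-butyldimethylsilyloxy)-7-methoxy-3-ArB-chroman-4-ol (3,4-cis)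
Conditions: RuCl[(R,R)-TsDPEN](p-cymene) (3 mol %), HCO2H/Et3N (1:2), EtOAc, 40 °C
Reagents that add atoms: none
Why: Noyori–Ikariya asymmetric transfer hydrogenation with dynamic kinetic resolution: Et3N epimerises C3 faster than the ketone is reduced, the (R,R) catalyst should deliver hydride to the carbonyl face that gives 4R (ring A plays the aryl role of an aryl alkyl ketone), and the C3 epimer that reacts is the one whose aryl group lies anti to the incoming hydride, so OH and aryl end up cis (3R,4R), while the amine-rich medium protects the acid-labile benzylic alcohol.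

Step 10
Reactants: 14 (3R,4R)-5-(tert-butyldimethylsilyloxy)-7-methoxy-3-ArB-chroman-4-ol
Product: 15 (3R,4R)-3-[4-hydroxy-2-methoxy-5-(3-methylbut-2-en-1-yl)phenyl]-7-methoxychroman-4,5-diol (target)
Conditions: TBAF (3 equiv), AcOH (3 equiv), THF, 0 °C → rt; work-up at pH 7
Reagents that add atoms: none
Why: Fluoride-mediated cleavage of both aryl silyl ethers under buffered, non-acidic conditions should leave the acid-labile benzylic C4–OH, the prenyl group and both stereocenters untouched.

**Compound list**

1 | 3,5-dimethoxyphenol | COc1cc(O)cc(OC)c1 | starting material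
2 | (3,5-dimethoxyphenoxy)methyl 2,2-dimethylpropanoate (pivalate) | COc1cc(OC)cc(OCOC(=O)C(C)(C)C)c1 | intermediate
3 | 4-bromo-3-methoxyphenol | COc1cc(O)ccc1Br | starting material
4 | 4-bromo-2-iodo-5-methoxyphenol | COc1cc(O)c(I)cc1Br | intermediate
5 | (4-bromo-2-iodo-5-methoxyphenoxy)tri(propan-2-yl)silane | COc1cc(O[Si](C(C)C)(C(C)C)C(C)C)c(I)cc1Br | intermediate
6 | {5-bromo-4-methoxy-2-[tri(propan-2-yl)silyloxy]phenyl}magnesium chloride | COc1cc(O[Si](C(C)C)(C(C)C)C(C)C)c([Mg]Cl)cc1Br | intermediate (not isolated)
7 | [4-bromo-5-methoxy-2-(3-methylbut-2-en-1-yl)phenoxy]tri(propan-2-yl)silane | COc1cc(O[Si](C(C)C)(C(C)C)C(C)C)c(CC=C(C)C)cc1Br | intermediate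
8 | [4-(ethoxyethynyl)-5-methoxy-2-(3-methylbut-2-en-1-yl)phenoxy]tri(propan-2-yl)silane | CCOC#Cc1cc(CC=C(C)C)c(O[Si](C(C)C)(C(C)C)C(C)C)cc1OC | intermediate
9 | (3,5-dimethoxyphenyl)(methylidene)oxonium trifluoromethanesulfonate (O-aryl oxocarbenium ion pair) | COc1cc(OC)cc([O+]=C)c1.[O-]S(=O)(=O)C(F)(F)F | intermediate (not isolated)
10 | 4-ethoxy-5,7-dimethoxy-3-{2-methoxy-5-(3-methylbut-2-en-1-yl)-4-[tri(propan-2-yl)silyloxy]phenyl}-2H-chromene | CCOC1=C(c2cc(CC=C(C)C)c(O[Si](C(C)C)(C(C)C)C(C)C)cc2OC)COc2cc(OC)cc(OC)c12 | intermediate (not isolated)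
11 | rac-5,7-dimethoxy-3-{2-methoxy-5-(3-methylbut-2-en-1-yl)-4-[tri(propan-2-yl)silyloxy]phenyl}-2,3-dihydro-4H-chromen-4-one | COc1cc(OC)c2c(c1)OCC(c1cc(CC=C(C)C)c(O[Si](C(C)C)(C(C)C)C(C)C)cc1OC)C2=O | intermediate
12 | rac-5-hydroxy-7-methoxy-3-{2-methoxy-5-(3-methylbut-2-en-1-yl)-4-[tri(propan-2-yl)silyloxy]phenyl}-2,3-dihydro-4H-chromen-4-one | COc1cc(O)c2c(c1)OCC(c1cc(CC=C(C)C)c(O[Si](C(C)C)(C(C)C)C(C)C)cc1OC)C2=O | intermediate
13 | rac-5-[tert-butyl(dimethyl)silyloxy]-7-methoxy-3-{2-methoxy-5-(3-methylbut-2-en-1-yl)-4-[tri(propan-2-yl)silyloxy]phenyl}-2,3-dihydro-4H-chromen-4-one | COc1cc(O[Si](C)(C)C(C)(C)C)c2c(c1)OCC(c1cc(CC=C(C)C)c(O[Si](C(C)C)(C(C)C)C(C)C)cc1OC)C2=O | intermediate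
14 | (3R,4R)-5-[tert-butyl(dimethyl)silyloxy]-7-methoxy-3-{2-methoxy-5-(3-methylbut-2-en-1-yl)-4-[tri(propan-2-yl)silyloxy]phenyl}-3,4-dihydro-2H-chromen-4-ol (3,4-cis) | COc1cc(O[Si](C)(C)C(C)(C)C)c2c(c1)OC[C@@H](c1cc(CC=C(C)C)c(O[Si](C(C)C)(C(C)C)C(C)C)cc1OC)[C@H]2O | intermediate
15 | (3R,4R)-3-[4-hydroxy-2-methoxy-5-(3-methylbut-2-en-1-yl)phenyl]-7-methoxy-3,4-dihydro-2H-chromene-4,5-diol (3,4-cis) | COc1cc(O)c2c(c1)OC[C@@H](c1cc(CC=C(C)C)c(O)cc1OC)[C@H]2O | target

**Step count and risks**

Total step count: 10 (step 1 for the ring A fragment, steps 2–5 for the ring B fragment, steps 6–10 after their union).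
Longest linear sequence: 9 steps (3 → 15, steps 2–10).

Steps most likely to fail:

1. Step 6 (proposed new method). Possible failure processes are:
   - alkylation of ring A of a second molecule of 2 by the oxocarbenium ion;
   - capture of the ketenium ion by pivalate, triflate or the 2'-methoxy oxygen instead of Friedel–Crafts closure;
   - acid-promoted hydration of the ynol ether before it is alkylated.

   Fallback with known chemistry, setting out from 8 and 2 and returning at 11:
   - Hydration of 8 (wet THF, cat. TsOH) should give ethyl [2-methoxy-5-(3-methylbut-2-en-1-yl)-4-(triisopropylsilyloxy)phenyl]acetate F1.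
   - Saponification (LiOH, THF/H2O, 0 °C → rt) gives the arylacetic acid F2.
   - Double deprotonation and silylation (LiN(SiMe3)2, Me3SiCl, THF, −78 °C) gives the bis(trimethylsilyl) ketene acetal F3.
   - Mukaiyama-type alkylation of F3 with 2 and TMSOTf (CH2Cl2, −78 °C) gives, after aqueous work-up, racemic 3-(3,5-dimethoxyphenoxy)-2-arylpropanoic acid F4. The free acid is made directly so that no basic ester cleavage, with its risk of β-elimination of the aryloxide, is needed.
   - Intramolecular Friedel–Crafts acylation through the mixed trifluoroacetic anhydride (TFAA, CH2Cl2, 0 °C), the classical chroman-4-one closure of 3-aryloxypropanoic acids, leads to 11.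

2. Step 9. Possible failure processes are:
   - slow hydride transfer to the hindered, electron-rich carbonyl;
   - C3 epimerisation too slow relative to reduction, which would erode diastereo- and enantioselectivity;
   - ionisation of the very electron-rich benzylic alcohol if the medium becomes acidic.

   Fallback, setting out from 13 and returning at 14: substrate-controlled reduction with LiBH(s-Bu)3 (THF, −78 °C) delivers hydride anti to the 3-aryl group. It should give the racemic cis alcohol, that is 14 together with its (3S,4S)-enantiomer F5. The enantiomers are separated by preparative chromatography on a chiral stationary phase to give 14.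

3. Step 5. Possible failure processes are:
   - sluggish oxidative addition into the electron-rich aryl bromide;
   - hydration or thermal fragmentation of the ynol ether during coupling or purification.

   Fallback, setting out from 7 and returning at 8: copper-catalysed aromatic Finkelstein exchange (NaI, CuI cat., N,N'-dimethylethane-1,2-diamine, dioxane, 110 °C) gives [4-iodo-5-methoxy-2-(3-methylbut-2-en-1-yl)phenoxy]triisopropylsilane F6. Stille coupling of F6 with the neutral stannane Bu3SnC≡COEt (Pd(PPh3)4, toluene, rt → 50 °C) then gives 8. This replaces both the electrophile and the basic zinc acetylide and uses the aryl iodide class on which this ynol ether coupling is established.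

**Further compounds**

F1 | step 6 | ethyl {2-methoxy-5-(3-methylbut-2-en-1-yl)-4-[tri(propan-2-yl)silyloxy]phenyl}acetate | CCOC(=O)Cc1cc(CC=C(C)C)c(O[Si](C(C)C)(C(C)C)C(C)C)cc1OC
F2 | step 6 | {2-methoxy-5-(3-methylbut-2-en-1-yl)-4-[tri(propan-2-yl)silyloxy]phenyl}acetic acid | OC(=O)Cc1cc(CC=C(C)C)c(O[Si](C(C)C)(C(C)C)C(C)C)cc1OC
F3 | step 6 | bis(trimethylsilyl) ketene acetal of F2 | C[Si](C)(C)OC(O[Si](C)(C)C)=Cc1cc(CC=C(C)C)c(O[Si](C(C)C)(C(C)C)C(C)C)cc1OC
F4 | step 6 | rac-3-(3,5-dimethoxyphenoxy)-2-{2-methoxy-5-(3-methylbut-2-en-1-yl)-4-[tri(propan-2-yl)silyloxy]phenyl}propanoic acid | OC(=O)C(COc1cc(OC)cc(OC)c1)c1cc(CC=C(C)C)c(O[Si](C(C)C)(C(C)C)C(C)C)cc1OC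
F5 | step 9 | (3S,4S)-enantiomer of 14, formed with 14 as the racemic cis alcohol | COc1cc(O[Si](C)(C)C(C)(C)C)c2c(c1)OC[C@H](c1cc(CC=C(C)C)c(O[Si](C(C)C)(C(C)C)C(C)C)cc1OC)[C@@H]2O
F6 | step 5 | [4-iodo-5-methoxy-2-(3-methylbut-2-en-1-yl)phenoxy]tri(propan-2-yl)silane | COc1cc(O[Si](C(C)C)(C(C)C)C(C)C)c(CC=C(C)C)cc1I
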